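Triumbelletin is cut at the benzene ring of ring C (the 7-hydroxycoumarin-8-yl unit; ring B is the central coumarin, ring A the umbelliferyl ether). C8 of ring C carries the bond to C8 of ring B and sits between the oxygenated carbons C7 and C8a, a 2-aryl resorcinol pattern. A thermal benzannulation of cyclobutenone with an aryl siloxyalkyne builds this benzene ring around the existing aryl–carbon bond, forming C8–C8a and C6–C7 and delivering the two oxygens differentiated (free OH at C8a, silyl ether at C7), so no aryl–aryl coupling is needed. The precursor is the triisopropylsilyl ynol ether of (2,6-dimethoxyphenyl)acetylene; its dimethoxyphenyl ring later becomes ring B.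

Key step: step 5

Assumption: the target structure fixes no configuration at the ring B–ring C biaryl axis, its only possible stereogenic element, so the axis is left uncontrolled (racemate or interconverting rotamers).

Step 1
Reactants: 1 2,6-dimethoxybenzaldehyde
Product: 2 2-ethynyl-1,3-dimethoxybenzene
Conditions: dimethyl (1-diazo-2-oxopropyl)phosphonate, K2CO3, MeOH, rt
Reagents that add atoms: dimethyl (1-diazo-2-oxopropyl)phosphonate, COP(=O)(OC)C(=[N+]=[N-])C(C)=O
Why: Ohira–Bestmann (Seyferth–Gilbert) homologation, in which methanolysis frees the diazophosphonate anion, this olefinates the non-enolisable aldehyde, and the diazoalkene loses N2 with a 1,2-hydrogen shift to give the terminal alkyne.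

Step 2
Reactants: 2 2-ethynyl-1,3-dimethoxybenzene; 3 triisopropylsilyl trifluoromethanesulfonate
Product: 6 [(2,6-dimethoxyphenyl)ethynyloxy]triisopropylsilane, via lithium acetylide 4 (not isolated), via lithium ynolate 5 (not isolated)
Conditions: n-BuLi, THF, −78 °C; cannulated into LiOOt-Bu (from t-BuOOH and LiN(SiMe3)2, THF, −78 °C), then 0 °C; 3, −78 → 0 °C; NaHCO3 work-up, rapid filtration through Et3N-deactivated silica
Reagents that add atoms: tert-butyl hydroperoxide, CC(C)(C)OO
Why: Electrophilic oxygenation of an acetylide, in which the acetylide carbon attacks the peroxide oxygen and expels tert-butoxide to give the ynolate, which the bulky silyl triflate should capture on oxygen, the standard access to aryl siloxyalkynes.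

Step 3
Reactants: 7 3-oxocyclobutane-1-carboxylic acid
Product: 8 3-bromocyclobutan-1-one
Conditions: HgO (red), Br2, MgSO4, CH2Cl2, reflux
Reagents that add atoms: bromine, BrBr
Why: Cristol–Firth variant of the Hunsdiecker bromodecarboxylation, in which HgO and Br2 convert the acid into the acyl hypobromite and radical loss of CO2 is followed by bromine capture, leaving the ketone intact.

Step 4
Reactants: 8 3-bromocyclobutan-1-one
Product: 9 cyclobut-2-en-1-one
Conditions: n-Bu3N, neat, rt; product distilled under reduced pressure into a −78 °C trap and kept as a cold toluene solution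
Reagents that add atoms: none
Why: Amine-induced dehydrobromination of a β-bromo ketone (E1cB through the enolate), with the volatile enone removed from the ammonium salt as it forms to limit polymerisation.

Step 5
Reactants: 6 [(2,6-dimethoxyphenyl)ethynyloxy]triisopropylsilane; 9 cyclobut-2-en-1-one
Product: 14 2-(2,6-dimethoxyphenyl)-3-(triisopropylsilyloxy)phenol, via vinylketene 10 (not isolated), via vinylcyclobutenone 11 (not isolated), via dienylketene 12 (not isolated), via cyclohexadienone 13 (not isolated)
Conditions: 9 (1.5 equiv, added in two portions), toluene, sealed tube, 80 °C then 110 °C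
Reagents that add atoms: none
Why: Heating opens 9 by 4π electrocyclic ring opening to vinylketene 10, whose carbonyl carbon is attacked by the nucleophilic aryl-bearing carbon of ynol ether 6 in a regioselective (2+2) cycloaddition that gives 11 with C8–C8a and C6–C7 in place. A second, reversible 4π opening of 11 gives dienylketene 12 with the vinyl group cis to the ketene-bearing carbon, and 6π electrocyclisation followed by enolisation of 13 delivers the phenol. The closest known reaction type is the Danheiser benzannulation of cyclobutenones with siloxyalkynes to give resorcinol monosilyl ethers. The benzene ring of ring C is closed by the 6π electrocyclisation that joins the ketene carbon (C8a) to the terminal vinyl carbon (C4a), made irreversible by aromatisation. No stereocentre persists, since the single sp3 centre of 11 is destroyed on ring opening and the biaryl axis is not controlled. The step needs only the regiochemistry of the ketene–alkyne union, which the oxygen-induced polarisation of the siloxyalkyne should secure against the bulk of the 2,6-dimethoxyphenyl group, whose blocked ortho positions also exclude cyclisation onto that ring.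

Step 6
Reactants: 14 2-(2,6-dimethoxyphenyl)-3-(triisopropylsilyloxy)phenol; 15 propiolic acid
Product: 16 2-(2,6-dimethoxyphenyl)-3-(triisopropylsilyloxy)phenyl prop-2-ynoate
Conditions: DCC, DMAP (5 mol %), CH2Cl2, −20 → 0 °C
Reagents that add atoms: none
Why: Steglich carbodiimide esterification, which can acylate only the one free phenolic oxygen because the benzannulation left the other as its silyl ether, with low temperature suppressing conjugate addition to the ynoate.

Step 7
Reactants: 16 2-(2,6-dimethoxyphenyl)-3-(triisopropylsilyloxy)phenyl prop-2-ynoate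
Product: 17 8-(2,6-dimethoxyphenyl)-7-(triisopropylsilyloxy)-2H-chromen-2-one
Conditions: Ph3PAuCl (5 mol %), AgOTf (5 mol %), ClCH2CH2Cl, rt → 50 °C
Reagents that add atoms: none
Why: Intramolecular hydroarylation of an aryl propiolate by cationic monovalent gold, in which π-activation of the alkyne, 6-endo-dig Friedel–Crafts attack by the only free ortho carbon (para to the silyloxy group) and protodeauration close the pyranone of ring C.

Step 8
Reactants: 17 8-(2,6-dimethoxyphenyl)-7-(triisopropylsilyloxy)-2H-chromen-2-one
Product: 18 8-(2,6-dimethoxyphenyl)-7-hydroxy-2H-chromen-2-one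
Conditions: Bu4NF, AcOH, THF, 0 °C
Reagents that add atoms: none
Why: Fluoride-induced desilylation of an aryl silyl ether, buffered with acetic acid so that the lactone stays closed; the silyl group has done its work of differentiating the two oxygens.

Step 9
Reactants: 18 8-(2,6-dimethoxyphenyl)-7-hydroxy-2H-chromen-2-one
Product: 19 8-(2,6-dihydroxyphenyl)-7-hydroxy-2H-chromen-2-one
Conditions: BBr3 (5 equiv), CH2Cl2, −78 °C → rt; then H2O
Reagents that add atoms: none
Why: Lewis-acid ether cleavage (boron–oxygen adduct, then bromide attack at methyl) of two aryl methyl ethers at low temperature, conditions to which the coumarin lactone is inert.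

Step 10
Reactants: 19 8-(2,6-dihydroxyphenyl)-7-hydroxy-2H-chromen-2-one
Product: 21 2,4-dihydroxy-3-(7-hydroxy-2-oxo-2H-chromen-8-yl)benzaldehyde, via iminium salt 20 (not isolated)
Conditions: (chloromethylene)dimethyliminium chloride (1.5–2 equiv), MeCN, 0 °C → rt; then H2O, 50 °C
Reagents that add atoms: (chloromethylene)dimethyliminium chloride, C[N+](C)=CCl.[Cl-]; water, O
Why: Vilsmeier–Haack formylation, in which the chloroiminium ion attacks the resorcinol ring at the carbon ortho to one hydroxyl and para to the other (the two such positions are equivalent), the lactone-deactivated phenol ring of ring C does not compete, and the first formyl group shuts down a second attack.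

Step 11
Reactants: 22 umbelliferone (7-hydroxy-2H-chromen-2-one); 23 tert-butyl bromoacetate
Product: 24 tert-butyl 2-[(2-oxo-2H-chromen-7-yl)oxy]acetate
Conditions: K2CO3, acetone, reflux
Reagents that add atoms: none
Why: Williamson O-alkylation of the acidic 7-hydroxyl with a reactive α-bromo ester under conditions that do not open the lactone.

Step 12
Reactants: 24 tert-butyl 2-[(2-oxo-2H-chromen-7-yl)oxy]acetate
Product: 25 2-[(2-oxo-2H-chromen-7-yl)oxy]acetic acid
Conditions: CF3CO2H, CH2Cl2, rt
Reagents that add atoms: none
Why: Acidolysis of a tert-butyl ester through the tert-butyl cation frees the acid without exposing the lactone to hydroxide.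

Step 13
Reactants: 21 2,4-dihydroxy-3-(7-hydroxy-2-oxo-2H-chromen-8-yl)benzaldehyde; 25 2-[(2-oxo-2H-chromen-7-yl)oxy]acetic acid
Product: 28 7-acetoxy-8-(7-acetoxy-2-oxo-2H-chromen-8-yl)-3-[(2-oxo-2H-chromen-7-yl)oxy]-2H-chromen-2-one, via mixed anhydride 26 (not isolated), via aryl ester 27 (not isolated)
Conditions: 25 (1.5 equiv), Ac2O, Et3N, 110 °C
Reagents that add atoms: acetic anhydride, CC(=O)OC(C)=O
Why: Perkin–Oglialoro condensation, in which the mixed anhydride acylates the hydroxyl ortho to the aldehyde, the aryloxy-activated methylene closes by intramolecular aldol addition and dehydration to form C3=C4 and the lactone of ring B, and the two remaining phenols are capped as acetates in the same pot.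

Step 14
Reactants: 28 7-acetoxy-8-(7-acetoxy-2-oxo-2H-chromen-8-yl)-3-[(2-oxo-2H-chromen-7-yl)oxy]-2H-chromen-2-one
Product: 29 triumbelletin
Conditions: HCl (1.25 M in MeOH), THF, 40 °C
Reagents that add atoms: none
Why: Acid-catalysed transesterification of two aryl acetates with methanol, mild conditions under which the three lactones and the aryl vinyl ether at C3 of ring B should remain intact.

Compound list
1 | 2,6-dimethoxybenzaldehyde | COc1cccc(OC)c1C=O | starting material
2 | 2-ethynyl-1,3-dimethoxybenzene | COc1cccc(OC)c1C#C | intermediate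
3 | triisopropylsilyl trifluoromethanesulfonate | CC(C)[Si](OS(=O)(=O)C(F)(F)F)(C(C)C)C(C)C | starting material
4 | lithium (2,6-dimethoxyphenyl)acetylide | COc1cccc(OC)c1C#C[Li] | intermediate
5 | lithium 2-(2,6-dimethoxyphenyl)ethynolate | COc1cccc(OC)c1C#CO[Li] | intermediate
6 | [(2,6-dimethoxyphenyl)ethynyloxy]triisopropylsilane | COc1cccc(OC)c1C#CO[Si](C(C)C)(C(C)C)C(C)C | intermediate
7 | 3-oxocyclobutane-1-carboxylic acid | O=C1CC(C(=O)O)C1 | starting material
8 | 3-bromocyclobutan-1-one | O=C1CC(Br)C1 | intermediate
9 | cyclobut-2-en-1-one | O=C1C=CC1 | intermediate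
10 | buta-1,3-dien-1-one (vinylketene) | C=CC=C=O | intermediate
11 | racemic 2-(2,6-dimethoxyphenyl)-4-ethenyl-3-(triisopropylsilyloxy)cyclobut-2-en-1-one | COc1cccc(OC)c1C1=C(O[Si](C(C)C)(C(C)C)C(C)C)C(C=C)C1=O | intermediate
12 | (3E)-2-(2,6-dimethoxyphenyl)-3-(triisopropylsilyloxy)hexa-1,3,5-trien-1-one | COc1cccc(OC)c1C(=C=O)/C(O[Si](C(C)C)(C(C)C)C(C)C)=C\C=C | intermediate
13 | 2-(2,6-dimethoxyphenyl)-3-(triisopropylsilyloxy)cyclohexa-2,4-dien-1-one | COc1cccc(OC)c1C1=C(O[Si](C(C)C)(C(C)C)C(C)C)C=CCC1=O | intermediate
14 | 2-(2,6-dimethoxyphenyl)-3-(triisopropylsilyloxy)phenol | COc1cccc(OC)c1-c1c(O)cccc1O[Si](C(C)C)(C(C)C)C(C)C | intermediate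
15 | propiolic acid | C#CC(=O)O | starting material
16 | 2-(2,6-dimethoxyphenyl)-3-(triisopropylsilyloxy)phenyl prop-2-ynoate | C#CC(=O)Oc1cccc(O[Si](C(C)C)(C(C)C)C(C)C)c1-c1c(OC)cccc1OC | intermediate
17 | 8-(2,6-dimethoxyphenyl)-7-(triisopropylsilyloxy)-2H-chromen-2-one | COc1cccc(OC)c1-c1c(O[Si](C(C)C)(C(C)C)C(C)C)ccc2ccc(=O)oc12 | intermediate
18 | 8-(2,6-dimethoxyphenyl)-7-hydroxy-2H-chromen-2-one | COc1cccc(OC)c1-c1c(O)ccc2ccc(=O)oc12 | intermediate
19 | 8-(2,6-dihydroxyphenyl)-7-hydroxy-2H-chromen-2-one | Oc1cccc(O)c1-c1c(O)ccc2ccc(=O)oc12 | intermediate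
20 | N-{[2,4-dihydroxy-3-(7-hydroxy-2-oxo-2H-chromen-8-yl)phenyl]methylidene}-N-methylmethanaminium chloride | C[N+](C)=Cc1ccc(O)c(-c2c(O)ccc3ccc(=O)oc23)c1O.[Cl-] | intermediate
21 | 2,4-dihydroxy-3-(7-hydroxy-2-oxo-2H-chromen-8-yl)benzaldehyde | O=Cc1ccc(O)c(-c2c(O)ccc3ccc(=O)oc23)c1O | intermediate
22 | umbelliferone (7-hydroxy-2H-chromen-2-one) | O=c1ccc2ccc(O)cc2o1 | starting material
23 | tert-butyl bromoacetate | CC(C)(C)OC(=O)CBr | starting material
24 | tert-butyl 2-[(2-oxo-2H-chromen-7-yl)oxy]acetate | CC(C)(C)OC(=O)COc1ccc2ccc(=O)oc2c1 | intermediate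
25 | 2-[(2-oxo-2H-chromen-7-yl)oxy]acetic acid | OC(=O)COc1ccc2ccc(=O)oc2c1 | intermediate
26 | acetic 2-[(2-oxo-2H-chromen-7-yl)oxy]acetic anhydride | CC(=O)OC(=O)COc1ccc2ccc(=O)oc2c1 | intermediate
27 | 3-acetoxy-2-(7-acetoxy-2-oxo-2H-chromen-8-yl)-6-formylphenyl 2-[(2-oxo-2H-chromen-7-yl)oxy]acetate | CC(=O)Oc1ccc(C=O)c(OC(=O)COc2ccc3ccc(=O)oc3c2)c1-c1c(OC(C)=O)ccc2ccc(=O)oc12 | intermediate
28 | 7-acetoxy-8-(7-acetoxy-2-oxo-2H-chromen-8-yl)-3-[(2-oxo-2H-chromen-7-yl)oxy]-2H-chromen-2-one | CC(=O)Oc1ccc2cc(Oc3ccc4ccc(=O)oc4c3)c(=O)oc2c1-c1c(OC(C)=O)ccc2ccc(=O)oc12 | intermediate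
29 | triumbelletin, 7-hydroxy-8-(7-hydroxy-2-oxo-2H-chromen-8-yl)-3-[(2-oxo-2H-chromen-7-yl)oxy]-2H-chromen-2-one | O=c1ccc2ccc(Oc3cc4ccc(O)c(-c5c(O)ccc6ccc(=O)oc56)c4oc3=O)cc2o1 | target

Total step count: 14. Longest linear sequence: 10 steps (1, 2, 5, 6, 7, 8, 9, 10, 13, 14).

Steps most likely to fail

1. Step 5. The hindered, electron-rich siloxyalkyne may combine too slowly with the short-lived vinylketene. Oligomerisation of cyclobutenone, O-acylation of the product phenol by ketene, or thermal silyl migration in the ynol ether would then take over. The fallback gives up the benzannulation for a cross-coupling and sets out from umbelliferone 22. Iodination (I2, KI, aqueous NH3, rt) should give 7-hydroxy-8-iodo-2H-chromen-2-one F1, and O-methylation (MeI, K2CO3, acetone) 8-iodo-7-methoxy-2H-chromen-2-one F2. Suzuki–Miyaura coupling with (2,6-dimethoxyphenyl)boronic acid (Pd(OAc)2, SPhos = 2-dicyclohexylphosphino-2',6'-dimethoxybiphenyl, anhydrous K3PO4, toluene, 100 °C) should then give 8-(2,6-dimethoxyphenyl)-7-methoxy-2H-chromen-2-one F3. BBr3 (CH2Cl2, −78 °C → rt) cleaves all three methyl ethers, and the sequence comes back to the route at triol 19.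

2. Step 13. Acylation and aldol closure at the crowded hydroxyl next to the biaryl axis may be sluggish, so that closure through an acetyl group (giving the ring without the aryloxy substituent) or incomplete condensation dominates. The fallback forms C4–C4a by electrophilic substitution of the resorcinol instead; it sets out from umbelliferone 22 and triol 19 and bypasses steps 10 to 14. Alkylation of 22 with ethyl bromoacetate (K2CO3, acetone) gives ethyl 2-[(2-oxo-2H-chromen-7-yl)oxy]acetate F4. Heating with tert-butoxybis(dimethylamino)methane (toluene, 90 °C) should give ethyl 3-(dimethylamino)-2-[(2-oxo-2H-chromen-7-yl)oxy]prop-2-enoate F5, a formylacetate equivalent. In methanesulfonic acid at rt the iminium form of F5 should attack 19 at the ring B carbon ortho to one hydroxyl and para to the other (Pechmann-type condensation). Loss of dimethylamine and lactonisation then lead directly to triumbelletin 29.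

3. Step 2. Oxygen transfer from the peroxide to the acetylide may be incomplete, for example through proton exchange with residual amine or hydroperoxide, so that the alkyne is returned and little ynolate is available for silylation. The fallback reaches the same ynolate by a carbenoid rearrangement and sets out from aldehyde 1. Addition of LiCHBr2 (CH2Br2, LiN(i-Pr)2, THF, −78 °C, cold acidic quench) should give racemic 2,2-dibromo-1-(2,6-dimethoxyphenyl)ethan-1-ol F6, and Dess–Martin oxidation (CH2Cl2, rt) 2,2-dibromo-1-(2,6-dimethoxyphenyl)ethan-1-one F7. Enolisation with LiN(SiMe3)2, then bromine–lithium exchange with n-BuLi (THF, −78 → 0 °C), triggers the 1,2-aryl shift known from the Kowalski homologation and gives ynolate 5. Silylation with 3 comes back to the route at 6.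

Further compounds
F1 | step 5 | 7-hydroxy-8-iodo-2H-chromen-2-one | O=c1ccc2ccc(O)c(I)c2o1
F2 | step 5 | 8-iodo-7-methoxy-2H-chromen-2-one | COc1ccc2ccc(=O)oc2c1I
F3 | step 5 | 8-(2,6-dimethoxyphenyl)-7-methoxy-2H-chromen-2-one | COc1cccc(OC)c1-c1c(OC)ccc2ccc(=O)oc12
F4 | step 13 | ethyl 2-[(2-oxo-2H-chromen-7-yl)oxy]acetate | CCOC(=O)COc1ccc2ccc(=O)oc2c1
F5 | step 13 | ethyl 3-(dimethylamino)-2-[(2-oxo-2H-chromen-7-yl)oxy]prop-2-enoate (alkene geometry not defined) | CCOC(=O)C(Oc1ccc2ccc(=O)oc2c1)=CN(C)C
F6 | step 2 | racemic 2,2-dibromo-1-(2,6-dimethoxyphenyl)ethan-1-ol | COc1cccc(OC)c1C(O)C(Br)Br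
F7 | step 2 | 2,2-dibromo-1-(2,6-dimethoxyphenyl)ethan-1-one | COc1cccc(OC)c1C(=O)C(Br)Br
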